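**Retrosynthetic overview**
- Target ⇐ Swern oxidation of an 11,12-diol that already carries the 1β-coumarate; the tetraol precursor ⇐ one LiAlH4 operation on a 5α,6α-epoxy diester (reduces both esters and opens the epoxide to the 5α-OH).
- Epoxide ⇐ α-face epoxidation of a drima-5,7-diene diester.
- Key disconnection C9–C10: the ester α-carbon C9, oxidised to a reversed-polarity (enolonium-type) centre, bonds to C10 of the tetrasubstituted ring-A alkene; this closes ring B and sets the quaternary C10 anti to the C1 silyl ether.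
- Cyclisation substrate ⇐ CBS reduction (sets C1) of an enone carrying an (E)-alkylidene succinate chain, made from an aldehyde, dimethyl maleate and PBu3.
- Ring A comes first (Stork–Danheiser chemistry on a bought cyclohexenone); ring B is formed second, in the key step.

Assumption: 3-ethoxy-2-methylcyclohex-2-en-1-one is bought as a catalogue compound (otherwise one step from 2-methylcyclohexane-1,3-dione).
Numbering: bicyclic compounds use drimane numbering (C4 gem-dimethyl, C10 angular methyl, C11 on C9, C12 on C8); β is the face of the C10 methyl.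

**Step 1**
Reactants: 1 3-ethoxy-2-methylcyclohex-2-en-1-one
Product: 3 3-ethoxy-2,6,6-trimethylcyclohex-2-en-1-one, via monomethyl enol ether 2 (not isolated)
Conditions: LiN(i-Pr)2, THF, −78 °C; MeI, → 0 °C; then LiN(i-Pr)2, −78 °C; MeI, → 23 °C
Reagents that add atoms: iodomethane, CI
Why: Stork–Danheiser kinetic α′-enolate alkylation of a vinylogous ester, run twice at C6 (the only kinetically acidic α-position); no stereocentre is formed.

**Step 2**
Reactants: 3 3-ethoxy-2,6,6-trimethylcyclohex-2-en-1-one; 4 allylmagnesium bromide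
Product: 6 3-allyl-2,4,4-trimethylcyclohex-2-en-1-one, via magnesium alkoxide 5 (not isolated)
Conditions: THF, 0 °C; then 1 M HCl, 0 → 23 °C
Reagents that add atoms: water, O (the ketone oxygen, delivered in the hydrolytic transposition)
Why: Stork–Danheiser 1,2-addition of the small, reactive allyl Grignard to the hindered carbonyl, then acid hydrolysis of the enol ether with allylic transposition, puts the chain on the carbon next to the gem-dimethyl group; no stereocentre.

**Step 3**
Reactants: 6 3-allyl-2,4,4-trimethylcyclohex-2-en-1-one; 7 dimethyl maleate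
Product: 9 dimethyl (2E)-2-[2-(2,6,6-trimethyl-3-oxocyclohex-1-en-1-yl)ethylidene]butanedioate, via keto aldehyde 8 (not isolated)
Conditions: O3, CH2Cl2, −78 °C; Me2S, → 23 °C; evaporate; then 7, PBu3, THF, 23 °C
Reagents that add atoms: ozone, [O-][O+]=O (aldehyde oxygen of 8 only)
Why: Ozonolysis cleaves the electron-rich terminal alkene (the tetrasubstituted enone alkene is deactivated), and a phosphine-mediated Wittig-type olefination (PBu3 plus maleate gives the succinate ylide) converts the acid-sensitive aldehyde in the same flask into the (E)-alkylidene succinate.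

**Step 4**
Reactants: 9 dimethyl (2E)-2-[2-(2,6,6-trimethyl-3-oxocyclohex-1-en-1-yl)ethylidene]butanedioate
Product: 10 dimethyl (2E)-2-{2-[(3R)-3-hydroxy-2,6,6-trimethylcyclohex-1-en-1-yl]ethylidene}butanedioate
Conditions: (S)-2-methyl-CBS-oxazaborolidine (20 mol%), BH3·SMe2, toluene, −30 °C; MeOH
Reagents that add atoms: none
Why: Corey–Bakshi–Shibata reduction, in which the α-methyl-substituted alkene arm acts as the large group (as phenyl does in acetophenone), so the (S)-catalyst gives the (R)-carbinol that becomes C1; the esters are untouched.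

**Step 5**
Reactants: 10 dimethyl (2E)-2-{2-[(3R)-3-hydroxy-2,6,6-trimethylcyclohex-1-en-1-yl]ethylidene}butanedioate
Product: 11 dimethyl (2E)-2-{2-[(3R)-2,6,6-trimethyl-3-(triethylsilyloxy)cyclohex-1-en-1-yl]ethylidene}butanedioate
Conditions: Et3SiCl, imidazole, DMF, 23 °C
Reagents that add atoms: chlorotriethylsilane, CC[Si](CC)(CC)Cl
Why: Standard silylation; it blocks oxa-Michael addition of the C1 alkoxide to the enoate under the basic conditions of the next step and supplies the bulky allylic group that steers that step.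

**Step 6**
Reactants: 11 dimethyl (2E)-2-{2-[(3R)-2,6,6-trimethyl-3-(triethylsilyloxy)cyclohex-1-en-1-yl]ethylidene}butanedioate
Product: 13 dimethyl 1β-(triethylsilyloxy)drima-5,7-diene-11,12-dioate, via lithium ester enolate 12 (not isolated)
Conditions: LiN(i-Pr)2, THF, −78 °C; then cannulated into Cu(O2CCH(Et)Bu)2 (2.5 equiv), THF, −78 → 0 °C, 5 mM
Reagents that add atoms: none
Why: Proposed new method: the lithium enolate of the saturated ester is oxidised by the cupric carboxylate to an ester-stabilised allyl radical, so the normally nucleophilic C9 becomes an enolonium-type centre that adds 6-endo to C10 of the electron-rich tetrasubstituted ring-A alkene anti to the pseudoaxial C1 silyl ether (methyl ends cis to O-1; the ester arm stays outside the allyl unit and ends pseudo-equatorial, 9β), and a second cupric ion oxidises the tertiary C5 radical with loss of H-6 to the conjugated 5,7-diene; the closest known reactions are the cupric-salt oxidative coupling of ester enolates and the Mn(OAc)3/Cu(OAc)2 oxidative radical cyclisation–elimination of unsaturated β-dicarbonyls.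

**Step 7**
Reactants: 13 dimethyl 1β-(triethylsilyloxy)drima-5,7-diene-11,12-dioate
Product: 14 dimethyl 5α,6α-epoxy-1β-(triethylsilyloxy)drim-7-ene-11,12-dioate
Conditions: DMDO, acetone, −20 °C
Reagents that add atoms: dimethyldioxirane, CC1(C)OO1
Why: Electrophilic epoxidation takes the distal, more electron-rich γ,δ-alkene of the dienoate, from the α face because the β face is blocked by the axial 4β- and 10β-methyl groups, which sets the C5–O bond α.

**Step 8**
Reactants: 14 dimethyl 5α,6α-epoxy-1β-(triethylsilyloxy)drim-7-ene-11,12-dioate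
Product: 16 drim-7-ene-1β,5α,11,12-tetraol, via silyl triol 15 (not isolated)
Conditions: LiAlH4, THF, 0 → 40 °C; H2O; then pyridinium p-toluenesulfonate, MeOH, 40 °C
Reagents that add atoms: none
Why: LiAlH4 reduces both esters and opens the vinyl epoxide by hydride attack at the allylic, less substituted C6 (trans-diaxial Fürst–Plattner opening), so the C5–O bond and the 5α configuration are kept; acid-catalysed methanolysis then removes the triethylsilyl ether.

**Step 9**
Reactants: 16 drim-7-ene-1β,5α,11,12-tetraol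
Product: 17 11,12-bis(triethylsilyloxy)drim-7-ene-1β,5α-diol
Conditions: Et3SiCl (2.1 equiv), imidazole, CH2Cl2, −40 → −20 °C
Reagents that add atoms: chlorotriethylsilane, CC[Si](CC)(CC)Cl
Why: Kinetic silylation takes the two primary hydroxyls and leaves the neopentyl secondary C1–OH and the tertiary C5–OH free.

**Step 10**
Reactants: 18 (E)-4-hydroxycinnamic acid
Product: 20 (E)-4-(tert-butyldimethylsilyloxy)cinnamic acid, via silyl ester 19 (not isolated)
Conditions: t-BuMe2SiCl (2.3 equiv), imidazole, DMF, 23 °C; then AcOH/THF/H2O, 23 °C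
Reagents that add atoms: tert-butylchlorodimethylsilane, CC(C)(C)[Si](C)(C)Cl
Why: Double silylation followed by selective hydrolysis of the much more labile silyl ester leaves the phenol protected as its aryl silyl ether.

**Step 11**
Reactants: 17 11,12-bis(triethylsilyloxy)drim-7-ene-1β,5α-diol; 20 (E)-4-(tert-butyldimethylsilyloxy)cinnamic acid
Product: 22 5α-hydroxy-11,12-bis(triethylsilyloxy)drim-7-en-1β-yl (E)-4-(tert-butyldimethylsilyloxy)cinnamate, via mixed anhydride 21 (not isolated)
Conditions: 2,4,6-Cl3C6H2COCl, Et3N, THF, 23 °C; then 17, 4-(dimethylamino)pyridine, toluene, 60 °C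
Reagents that add atoms: 2,4,6-trichlorobenzoyl chloride, O=C(Cl)c1c(Cl)cc(Cl)cc1Cl (in anhydride 21 only)
Why: Yamaguchi esterification acylates the hindered equatorial C1–OH at oxygen (configuration retained), while the tertiary C5–OH is inert.

**Step 12**
Reactants: 22 5α-hydroxy-11,12-bis(triethylsilyloxy)drim-7-en-1β-yl (E)-4-(tert-butyldimethylsilyloxy)cinnamate
Product: 23 5α,11,12-trihydroxydrim-7-en-1β-yl (E)-4-(tert-butyldimethylsilyloxy)cinnamate
Conditions: pyridinium p-toluenesulfonate, MeOH/CH2Cl2, 0 → 23 °C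
Reagents that add atoms: none
Why: Mild acid methanolysis removes the primary alkyl triethylsilyl ethers, while the acid-stable aryl silyl ether and the cinnamate ester survive.

**Step 13**
Reactants: 23 5α,11,12-trihydroxydrim-7-en-1β-yl (E)-4-(tert-butyldimethylsilyloxy)cinnamate
Product: 24 5α-hydroxy-11,12-dioxodrim-7-en-1β-yl (E)-4-(tert-butyldimethylsilyloxy)cinnamate
Conditions: (COCl)2, DMSO, CH2Cl2, −78 °C; Et3N, −78 → −30 °C
Reagents that add atoms: none
Why: Swern oxidation activates both primary hydroxyls before base is added, so the 1,4-diol gives the ene-dialdehyde and not a lactol or lactone; cold Et3N does not epimerise C9 and the tertiary alcohol cannot be oxidised.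

**Step 14**
Reactants: 24 5α-hydroxy-11,12-dioxodrim-7-en-1β-yl (E)-4-(tert-butyldimethylsilyloxy)cinnamate
Product: 25 (1R,5R,9R,10S)-5α-hydroxy-11,12-dioxodrim-7-en-1β-yl (E)-3-(4-hydroxyphenyl)prop-2-enoate
Conditions: Bu4NF, AcOH, THF, 0 °C
Reagents that add atoms: none
Why: Acetic-acid-buffered fluoride cleaves the aryl silyl ether fast under near-neutral conditions that leave the base-sensitive C9 aldehyde centre and the δ-hydroxy enal intact.

**Compound list**
1 | 3-ethoxy-2-methylcyclohex-2-en-1-one | CCOC1=C(C)C(=O)CCC1 | starting material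
2 | 3-ethoxy-2,6-dimethylcyclohex-2-en-1-one (racemic, not isolated) | CCOC1=C(C)C(=O)C(C)CC1 | intermediate
3 | 3-ethoxy-2,6,6-trimethylcyclohex-2-en-1-one | CCOC1=C(C)C(=O)C(C)(C)CC1 | intermediate
4 | allylmagnesium bromide | C=CC[Mg]Br | starting material
5 | bromomagnesium 1-allyl-3-ethoxy-2,6,6-trimethylcyclohex-2-en-1-olate (racemic, not isolated) | CCOC1=C(C)C(CC=C)(O[Mg]Br)C(C)(C)CC1 | intermediate
6 | 3-allyl-2,4,4-trimethylcyclohex-2-en-1-one | C=CCC1=C(C)C(=O)CCC1(C)C | intermediate
7 | dimethyl maleate | COC(=O)/C=C\C(=O)OC | starting material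
8 | 2-(2,6,6-trimethyl-3-oxocyclohex-1-en-1-yl)acetaldehyde (not isolated) | O=CCC1=C(C)C(=O)CCC1(C)C | intermediate
9 | dimethyl (2E)-2-[2-(2,6,6-trimethyl-3-oxocyclohex-1-en-1-yl)ethylidene]butanedioate | COC(=O)C/C(=C\CC1=C(C)C(=O)CCC1(C)C)C(=O)OC | intermediate
10 | dimethyl (2E)-2-{2-[(3R)-3-hydroxy-2,6,6-trimethylcyclohex-1-en-1-yl]ethylidene}butanedioate | COC(=O)C/C(=C\CC1=C(C)[C@H](O)CCC1(C)C)C(=O)OC | intermediate
11 | dimethyl (2E)-2-{2-[(3R)-2,6,6-trimethyl-3-(triethylsilyloxy)cyclohex-1-en-1-yl]ethylidene}butanedioate | COC(=O)C/C(=C\CC1=C(C)[C@H](O[Si](CC)(CC)CC)CCC1(C)C)C(=O)OC | intermediate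
12 | lithium enolate of 11 at the CH2CO2Me arm (enolate geometry not defined, not isolated) | [Li+].COC([O-])=C/C(=C\CC1=C(C)[C@H](O[Si](CC)(CC)CC)CCC1(C)C)C(=O)OC | intermediate
13 | dimethyl 1β-(triethylsilyloxy)drima-5,7-diene-11,12-dioate (9α-H, 9β-CO2Me, 10β-Me) | CC1(C)CC[C@@H](O[Si](CC)(CC)CC)[C@]2(C)[C@@H](C(=O)OC)C(C(=O)OC)=CC=C12 | intermediate
14 | dimethyl 5α,6α-epoxy-1β-(triethylsilyloxy)drim-7-ene-11,12-dioate | CC1(C)CC[C@@H](O[Si](CC)(CC)CC)[C@]2(C)[C@@H](C(=O)OC)C(C(=O)OC)=C[C@@H]3O[C@]123 | intermediate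
15 | 1β-(triethylsilyloxy)drim-7-ene-5α,11,12-triol (not isolated) | CC1(C)CC[C@@H](O[Si](CC)(CC)CC)[C@]2(C)[C@@H](CO)C(CO)=CC[C@@]12O | intermediate
16 | drim-7-ene-1β,5α,11,12-tetraol | CC1(C)CC[C@@H](O)[C@]2(C)[C@@H](CO)C(CO)=CC[C@@]12O | intermediate
17 | 11,12-bis(triethylsilyloxy)drim-7-ene-1β,5α-diol | CC1(C)CC[C@@H](O)[C@]2(C)[C@@H](CO[Si](CC)(CC)CC)C(CO[Si](CC)(CC)CC)=CC[C@@]12O | intermediate
18 | (E)-4-hydroxycinnamic acid (p-coumaric acid) | OC(=O)/C=C/c1ccc(O)cc1 | starting material
19 | tert-butyldimethylsilyl (E)-4-(tert-butyldimethylsilyloxy)cinnamate (not isolated) | CC(C)(C)[Si](C)(C)OC(=O)/C=C/c1ccc(O[Si](C)(C)C(C)(C)C)cc1 | intermediate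
20 | (E)-4-(tert-butyldimethylsilyloxy)cinnamic acid | OC(=O)/C=C/c1ccc(O[Si](C)(C)C(C)(C)C)cc1 | intermediate
21 | (E)-4-(tert-butyldimethylsilyloxy)cinnamic 2,4,6-trichlorobenzoic anhydride (not isolated) | O=C(/C=C/c1ccc(O[Si](C)(C)C(C)(C)C)cc1)OC(=O)c1c(Cl)cc(Cl)cc1Cl | intermediate
22 | 5α-hydroxy-11,12-bis(triethylsilyloxy)drim-7-en-1β-yl (E)-4-(tert-butyldimethylsilyloxy)cinnamate | CC1(C)CC[C@@H](OC(=O)/C=C/c2ccc(O[Si](C)(C)C(C)(C)C)cc2)[C@]2(C)[C@@H](CO[Si](CC)(CC)CC)C(CO[Si](CC)(CC)CC)=CC[C@@]12O | intermediate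
23 | 5α,11,12-trihydroxydrim-7-en-1β-yl (E)-4-(tert-butyldimethylsilyloxy)cinnamate | CC1(C)CC[C@@H](OC(=O)/C=C/c2ccc(O[Si](C)(C)C(C)(C)C)cc2)[C@]2(C)[C@@H](CO)C(CO)=CC[C@@]12O | intermediate
24 | 5α-hydroxy-11,12-dioxodrim-7-en-1β-yl (E)-4-(tert-butyldimethylsilyloxy)cinnamate | CC1(C)CC[C@@H](OC(=O)/C=C/c2ccc(O[Si](C)(C)C(C)(C)C)cc2)[C@]2(C)[C@@H](C=O)C(C=O)=CC[C@@]12O | intermediate
25 | (1R,5R,9R,10S)-5α-hydroxy-11,12-dioxodrim-7-en-1β-yl (E)-3-(4-hydroxyphenyl)prop-2-enoate (CNP0323926.1) | CC1(C)CC[C@@H](OC(=O)/C=C/c2ccc(O)cc2)[C@]2(C)[C@@H](C=O)C(C=O)=CC[C@@]12O | target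

**Step count**
Total: 14 steps. Longest linear sequence: 13 steps (1 → 25 through steps 1–9 and 11–14); step 10 is the one-step side branch to acid 20.

**Three steps most likely to fail**

Step 6 (key oxidative cyclisation). The stabilised C9 radical may dimerise, add 5-exo, or fail to attack the hindered tetrasubstituted alkene, and the C9 configuration rests on a conformational argument. The fallback builds ring B by a thermal Diels–Alder reaction instead. It sets out from 3: Stork–Danheiser addition of vinylmagnesium bromide and acid work-up give 2,4,4-trimethyl-3-vinylcyclohex-2-en-1-one F1. (S)-2-Methyl-CBS-oxazaborolidine/BH3·SMe2 reduction gives (1R)-2,4,4-trimethyl-3-vinylcyclohex-2-en-1-ol F2, and Et3SiCl/imidazole gives triethyl{[(1R)-2,4,4-trimethyl-3-vinylcyclohex-2-en-1-yl]oxy}silane F3. Heating F3 with dimethyl acetylenedicarboxylate in toluene at 110 °C adds the alkyne anti to the silyl ether and gives dimethyl 1β-(triethylsilyloxy)drima-5,8-diene-11,12-dioate F4. Deprotonation at the doubly allylic C7 with LiN(i-Pr)2 and protonation of the dienolate at C9 from the α face (AcOH, −78 °C) comes back to the route at 13.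

Step 8 (hydride opening of the vinyl epoxide). Hydride must reach C6 from the β face between two syn-axial methyl groups, and SN2′ delivery to C8 would give the Δ6 isomer. The fallback cleaves the C6–O bond by electron transfer, which needs no backside attack. It sets out from 14: SmI2 in THF/MeOH at −78 °C reduces the vinylogous epoxy ester and, after α-protonation, gives dimethyl 5α-hydroxy-1β-(triethylsilyloxy)drim-6-ene-11,12-dioate F5. A short treatment with DBU moves the double bond back into conjugation and gives dimethyl 5α-hydroxy-1β-(triethylsilyloxy)drim-7-ene-11,12-dioate F6. LiAlH4, then pyridinium p-toluenesulfonate in MeOH, takes F6 through 15 back to the route at 16.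

Step 3 (ozonolysis and olefination through keto aldehyde 8). Aldehyde 8 is a Z-configured 1,5-dicarbonyl with a very acidic CH2, so it can condense with itself or close to a pyranol before the ylide reacts. The fallback removes the ketone before the aldehyde is made. It sets out from 6: CBS reduction as in step 4 gives (1R)-3-allyl-2,4,4-trimethylcyclohex-2-en-1-ol F7, and Et3SiCl/imidazole gives {[(1R)-3-allyl-2,4,4-trimethylcyclohex-2-en-1-yl]oxy}triethylsilane F8. OsO4 (cat.)/NaIO4 with 2,6-lutidine cleaves only the terminal alkene and gives the ordinary, non-acidic aldehyde 2-[(3R)-2,6,6-trimethyl-3-(triethylsilyloxy)cyclohex-1-en-1-yl]acetaldehyde F9. PBu3/dimethyl maleate olefination of F9 comes back to the route at 11.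

**Further compounds**
F1 | step 6 | 2,4,4-trimethyl-3-vinylcyclohex-2-en-1-one | C=CC1=C(C)C(=O)CCC1(C)C
F2 | step 6 | (1R)-2,4,4-trimethyl-3-vinylcyclohex-2-en-1-ol | C=CC1=C(C)[C@H](O)CCC1(C)C
F3 | step 6 | triethyl{[(1R)-2,4,4-trimethyl-3-vinylcyclohex-2-en-1-yl]oxy}silane | C=CC1=C(C)[C@H](O[Si](CC)(CC)CC)CCC1(C)C
F4 | step 6 | dimethyl 1β-(triethylsilyloxy)drima-5,8-diene-11,12-dioate | CC1(C)CC[C@@H](O[Si](CC)(CC)CC)[C@]2(C)C(C(=O)OC)=C(C(=O)OC)CC=C12
F5 | step 8 | dimethyl 5α-hydroxy-1β-(triethylsilyloxy)drim-6-ene-11,12-dioate (C8 epimers) | CC1(C)CC[C@@H](O[Si](CC)(CC)CC)[C@]2(C)[C@@H](C(=O)OC)C(C(=O)OC)C=C[C@@]12O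
F6 | step 8 | dimethyl 5α-hydroxy-1β-(triethylsilyloxy)drim-7-ene-11,12-dioate | CC1(C)CC[C@@H](O[Si](CC)(CC)CC)[C@]2(C)[C@@H](C(=O)OC)C(C(=O)OC)=CC[C@@]12O
F7 | step 3 | (1R)-3-allyl-2,4,4-trimethylcyclohex-2-en-1-ol | C=CCC1=C(C)[C@H](O)CCC1(C)C
F8 | step 3 | {[(1R)-3-allyl-2,4,4-trimethylcyclohex-2-en-1-yl]oxy}triethylsilane | C=CCC1=C(C)[C@H](O[Si](CC)(CC)CC)CCC1(C)C
F9 | step 3 | 2-[(3R)-2,6,6-trimethyl-3-(triethylsilyloxy)cyclohex-1-en-1-yl]acetaldehyde | O=CCC1=C(C)[C@H](O[Si](CC)(CC)CC)CCC1(C)C
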